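(The numbers of this flask come from no measurement; the result is computed.)

A small charge of substrate, added in two portions, meets twice its amount of partner in this flask, and you want to know where each substrate molecule ends up.

substrate 48 mM (in portions, 2); partner 96.0 mM; time 1.0 h; the portions of substrate follow each other after 12 s, the first at the start

    substrate → open intermediate (k1 = 0.250 s⁻¹)
    partner → second intermediate (k2 = 0.123 s⁻¹)
    open intermediate + second intermediate → target (k3 = 2.17 L mol⁻¹ s⁻¹)
    2 second intermediate → homo product (k4 = 0.246 L mol⁻¹ s⁻¹)
    open intermediate → side product (k5 = 0.0115 s⁻¹)
    2 substrate → self-condensation product (k6 = 0.00316 L mol⁻¹ s⁻¹)
    partner + target ⇌ idle adduct, settled at all times (K7 = 170 L mol⁻¹)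

- a species is counted by the substrate in it: one self-condensation product counts as two
- amounts and yields of target count idle adduct too
- for a step with 2 of a species take k times the square, and two of it per event
- the reaction counts as stopped when no species that holds the substrate changes by six tenths of a point or more over the second half of the time
- run time (flask): 1.0 h

- which holds at 1.0 h: what has brought the reaction to rest, or that it has not come to rest (it is still moving / all of the substrate has reacted)
- the target standing at 1.0 h, as a percentage of the substrate charged
- the side product standing at 1.0 h, as a percentage of the substrate charged

Follow one substrate molecule. It opens with a half-life of 2.77 s, and partner turns into second intermediate with a half-life of 5.64 s; both times are far shorter than the 1.0 h run, so I expect the substrate to have reacted by the end. The open intermediate then stands at a fork: capture at k3[J], where [J] is the second intermediate concentration, or loss to side product at k5. Its chance of capture is therefore [J]/([J]+J*), where J* = k5/k3 = 5.30 mM is the even-odds level, the [J] at which both branches run equally fast, and the selectivity factor, target over side product, is [J]/J*. I take [J] as the partner excess, 48.0 mM, counting one second intermediate per target and none for homo product, which gives a capture chance of 90.1 %, so 9.90 % goes to side product.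

The forecast, lower on target than my figure, says all of the substrate has reacted, with 85 % target and 15 % side product, on the grounds of “capture about five to ten times faster than side-product loss”.

In the simulation of this flask all of the substrate has reacted, with 86.6 % target and 13.4 % side product at 1.0 h. Read through J*, these yields say the open intermediate in this flask met a mean [J], weighted by how much open intermediate stood at each moment, of 34.2 mM, lower than my 48.0 mM.

In the flask, capture and loss ran together while open intermediate stood: at 0.00333 h it held 20.2 % of the charge, with second intermediate at 49.5 mM. By 0.0500 h, target in this flask stood at 86.6 % and side product at 13.4 %. In the neighbour flask with 190 mM of substrate, the yields are 45.6 % target and 54.2 % side product, so side product holds most of the substrate, and the same reading gives a mean [J] of 4.46 mM, below J*.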